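Assumptions: (S)-(+)-terpinen-4-ol is bought enantiopure. Atom labels C1–C15 follow daucane numbering (C1 = quaternary C–CH3, C4 = C(OH)iPr, C5 = ring-fusion CH, C6 = CH–O, C8/C9 = epoxide). β is the face carrying 4-OH.

## Retrosynthetic overview
1. Target ⇐ ferutinin by α-face epoxidation, and ferutinin ⇐ 4β,6α-dihydroxydauc-8-ene by O6-selective acylation.
2. The seven-membered ring is formed last. C8=C9 comes from isomerisation/RCM. C6–C7 and the C6 carbinol come from a visible-light acridinium/chromium methallylation of a β-hydroxy aldehyde (key step, new).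
3. The quaternary C1 is set by adding its methyl last, syn to 4-OH, through an alkoxide-directed cuprate addition to a 2-butenylcyclopentenecarbaldehyde. C5 is then set by equilibration.
4. The C10 chain is built on the vinylogous methyl of the enal by an allylation/Cope sequence in which all primary products converge.
5. The five-membered ring is formed first, by ozonolysis/aldol ring contraction of (S)-terpinen-4-ol. Its C4 is the only purchased stereocentre.

## Route

**Step 1**
Reactants: 1, (S)-(+)-terpinen-4-ol
Product: 2, (S)-terpinen-4-yl triethylsilyl ether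
Conditions: TESOTf, 2,6-lutidine, CH2Cl2, 0 °C
Reagents that add atoms: TESOTf, CC[Si](CC)(CC)OS(=O)(=O)C(F)(F)F
Why: Silyl protection of the tertiary alcohol leaves C4 untouched and blocks retro-aldol and acid-assisted β-elimination once the β-oxy aldehyde is unveiled.

**Step 2**
Reactants: 2
Product: 3, (S)-3-isopropyl-6-oxo-3-(triethylsilyloxy)heptanal
Conditions: O3, CH2Cl2, −78 °C; then Me2S, −78 °C → rt
Reagents that add atoms: ozone, [O-][O+]=O
Why: Ozonolysis cleaves the only alkene to the 1,6-keto aldehyde, and C4 is not involved.

**Step 3**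
Reactants: 3
Product: 4, (R)-5-isopropyl-2-methyl-5-(triethylsilyloxy)cyclopent-1-ene-1-carbaldehyde
Conditions: Bn2NH·TFA (0.5 equiv), toluene, 50 °C
Reagents that add atoms: none
Why: In this enamine-mediated intramolecular aldol condensation the aldehyde α-carbon (C5) attacks the methyl ketone (C1), and the free C1–OH leaves faster than the hindered, weakly basic OTES, giving the ring-contracted enal.

**Step 4**
Reactants: 4; 5, allyl bromide
Product: 6, (R)-2-(but-3-en-1-yl)-5-isopropyl-5-(triethylsilyloxy)cyclopent-1-ene-1-carbaldehyde
Conditions: KHMDS, THF, −78 °C; 5, → rt; then toluene, 120 °C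
Reagents that add atoms: allyl bromide, C=CCBr
Why: Deconjugative dienolate allylation is followed by Cope rearrangement. The methyl cis to CHO is deprotonated, and the α-C-allyl (Cope), O-allyl (Claisen then Cope) and direct γ-allyl products all converge on the conjugated γ-allylated enal, with no stereocentre created.

**Step 5**
Reactants: 6
Product: 7, (R)-2-(but-3-en-1-yl)-5-hydroxy-5-isopropylcyclopent-1-ene-1-carbaldehyde
Conditions: HF·pyridine, THF/pyridine, 0 °C → rt
Reagents that add atoms: none
Why: Desilylation frees 4-OH, and enal 7 has no α-H so it cannot undergo retro-aldol or E1cB loss of that hydroxyl.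

**Step 6**
Reactants: 7
Product: 8, (1R,2S,5R)-2-(but-3-en-1-yl)-5-hydroxy-2-methyl-5-isopropylcyclopentane-1-carbaldehyde (CH3, CHO and OH β; butenyl, H5 and iPr α)
Conditions: Me2CuLi (4 equiv, from MeLi/CuI), TMSCl, Et2O, −78 → −20 °C; aq. citric acid/THF; cat. Et3N, CH2Cl2
Reagents that add atoms: methyllithium (as Me2CuLi), [Li]C
Why: In this organocuprate 1,4-addition the C4 alkoxide binds the cuprate and the α-iPr blocks the other face, so CH3 enters C1 from the β face, and C5 then equilibrates to the aldehyde trans to both iPr and the butenyl chain.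

**Step 7 (key step)**
Reactants: 8; 9, methallyltrimethylsilane
Product: 10, diol-diene (C1 S, C4 R, C5 S, C6 S): the C5 substituent is now (S)-CH(OH)CH2C(CH3)=CH2
Conditions: 9 (2 equiv), 9-mesityl-10-methylacridinium ClO4 (3 mol %), CrCl2 (10 mol %), dtbbpy (12 mol %), MeCN/CH2Cl2, 450 nm LEDs, rt; then K2CO3, MeOH
Reagents that add atoms: methallyltrimethylsilane, C=C(C)C[Si](C)(C)C
Why: Proposed new method: the excited acridinium (about +2.1 V) oxidises only the allylsilane (about +1.6 V; the terminal alkene lies above +2.5 V); desilylation gives the methallyl radical, Cr(II) captures it as methallyl–Cr(III), and this adds to the aldehyde through a closed six-membered transition state while Cr also holds O4; that chelate fixes the C=O rotamer toward O4 and leaves only the outer face open (the inner face carries axial C3), giving 6S; the released Me3Si+ silylates the Cr alkoxide and the acridine radical returns Cr(III) to Cr(II), so the cycle is redox-neutral and base-free, which protects this retro-aldol-prone aldehyde; the closest known chemistry is photoredox/chromium carbonyl allylation from alkenes and Nozaki–Hiyama allylation.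

**Step 8**
Reactants: 10
Product: 12, 4β,6α-dihydroxydauc-8-ene, via 11, the (E)-but-2-enyl isomer of 10 (not isolated)
Conditions: RuHCl(CO)(PPh3)3 (5 mol %), toluene, 80 °C; then Hoveyda–Grubbs II (7 mol %), 80 °C (− propene)
Reagents that add atoms: none
Why: Ru–H moves the monosubstituted alkene by one position faster than it touches the 1,1-disubstituted one, and ring-closing metathesis then forms the trisubstituted C8=C9 of the trans-fused cycloheptene without affecting any stereocentre.

**Step 9**
Reactants: 12; 13, 4-acetoxybenzoic acid
Product: 15, ferutinin, via 14, O-acetylferutinin (not isolated)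
Conditions: 13, EDC·HCl, DMAP, CH2Cl2, rt → 40 °C; then pyrrolidine, 0 °C → rt
Reagents that add atoms: 4-acetoxybenzoic acid, CC(=O)Oc1ccc(cc1)C(=O)O
Why: Steglich esterification acylates only the secondary 6-OH because the tertiary 4-OH is inert, and aminolysis then removes the aryl acetate far faster than the hindered benzoate, with C6 retained.

**Step 10**
Reactants: 15
Product: 16, target
Conditions: mCPBA, NaHCO3, CH2Cl2, 0 °C
Reagents that add atoms: mCPBA, O=C(OO)c1cccc(Cl)c1
Why: Prilezhaev epoxidation attacks the only alkene from the α face, opposite the angular β-CH3 that sits over C9/C10, which sets 8R,9S, and the bicarbonate buffer prevents acid-induced opening.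

## Compound list
1 | (S)-(+)-terpinen-4-ol | CC1=CC[C@](O)(C(C)C)CC1 | starting material
2 | TES ether of 1 | CC1=CC[C@](O[Si](CC)(CC)CC)(C(C)C)CC1 | intermediate
3 | (S)-3-isopropyl-6-oxo-3-(TESO)heptanal | O=CC[C@](O[Si](CC)(CC)CC)(C(C)C)CCC(C)=O | intermediate
4 | (R)-5-isopropyl-2-methyl-5-(TESO)cyclopentenecarbaldehyde | O=CC1=C(C)CC[C@@]1(O[Si](CC)(CC)CC)C(C)C | intermediate
5 | allyl bromide | C=CCBr | starting material
6 | 2-butenyl TES enal | O=CC1=C(CCC=C)CC[C@@]1(O[Si](CC)(CC)CC)C(C)C | intermediate
7 | 2-butenyl hydroxy enal | O=CC1=C(CCC=C)CC[C@@]1(O)C(C)C | intermediate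
8 | quaternary β-hydroxy aldehyde | CC(C)[C@]1(O)CC[C@](C)(CCC=C)[C@H]1C=O | intermediate
9 | methallyltrimethylsilane | C=C(C)C[Si](C)(C)C | starting material
10 | diol-diene | CC(C)[C@]1(O)CC[C@](C)(CCC=C)[C@H]1[C@@H](O)CC(C)=C | intermediate
11 | isomerised diol-diene (not isolated) | CC(C)[C@]1(O)CC[C@](C)(C/C=C/C)[C@H]1[C@@H](O)CC(C)=C | intermediate
12 | 4β,6α-dihydroxydauc-8-ene | CC(C)[C@]1(O)CC[C@]2(C)CC=C(C)C[C@H](O)[C@H]21 | intermediate
13 | 4-acetoxybenzoic acid | CC(=O)Oc1ccc(cc1)C(=O)O | starting material
14 | O-acetylferutinin (not isolated) | CC(C)[C@]1(O)CC[C@]2(C)CC=C(C)C[C@H](OC(=O)c3ccc(OC(C)=O)cc3)[C@H]21 | intermediate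
15 | ferutinin | CC(C)[C@]1(O)CC[C@]2(C)CC=C(C)C[C@H](OC(=O)c3ccc(O)cc3)[C@H]21 | intermediate
16 | target | CC(C)[C@]1(O)CC[C@]2(C)C[C@@H]3O[C@]3(C)C[C@H](OC(=O)c3ccc(O)cc3)[C@H]21 | target

## Step count
Total steps: 10. Longest linear sequence: 10.

## Steps most likely to fail
1. **Step 7 (new photoredox/Cr methallylation).** Catalyst turnover may be poor, or a background Sakurai addition may erode the diastereomer ratio.
2. **Step 3 (aldol condensation).** Enamine-driven loss of the β-OTES group, or closure to the acetylcyclopentene regioisomer, could compete. Fallback: avoid amine catalysis by converting the aldehyde of 3 to its silyl enol ether (TBSOTf/Et3N), closing the ring by a TiCl4-mediated intramolecular Mukaiyama aldol onto the ketone, and dehydrating the tertiary C1 carbinol with Burgess reagent.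
3. **Step 6 (cuprate addition to a tetrasubstituted enal).** Reactivity may be low, 1,2-addition may intervene, or face selectivity may be poor. Fallback: tethered radical methylation, in which 4-OH is silylated with BrCH2SiMe2Cl, a 6-endo radical conjugate addition to C1 is run with (TMS)3SiH/AIBN (the tether forces syn delivery), and the C–Si bond is protodesilylated with TBAF in DMF to leave the β-CH3.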